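All runs were generated by integration for substances that don't exist, and the scatter is random.

At early times the summer run shows 0.2% product at 0.833 h, and we ask how far one straight line from the start carries. That run is the very flask asked about.

| setting | summer | flask |
|---|---|---|
| starting material | 1.6 M | 1.6 M |
| partner | 1.2 equiv | 1.20 equiv |
| free catalyst | 0.5 mol% | 0.5 mol% |
| remark | the very flask that is asked about, followed so far |  |
| time |  | 20 h |

- summer (time / h: product / %, starting material / %): 0.833: 0.2, 99.4; 1.50: 1.9, 97.4; 3.00: 4.7, 95.1; 5.00: 7.4, 93.0; 10.0: 12.4, 86.1

(scatter of a reading: 1 percentage point)

- the numbers in the tables scatter by 1 percentage point (one standard deviation)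

1. amount of product in percent of the starting material charged, at 1.0 h, 5.0 h and 20 h

We build the flask up one process at a time, starting with the main step at a steady pace. The last reading, 12.4% at 10.0 h on a loading of 0.5 mol%, gives 2.48 h⁻¹. This n is the turnover rate, the moles of product made per hour per mole of catalyst charged. A steady n gives 1.24% at 1.0 h, 6.20% at 5.0 h and 24.8% at 20 h. The reading at 5.00 h lies 1.2 percentage points above this line and the first reading 0.83 points below it, both close to the scatter of 1 point, so we draw no induction.

Next we let the rate follow the starting material. The fraction of starting material not turned into product after 10.0 h is then squared at 20 h, which lowers the last figure to 23.3%. We add no further loss of material to our reckoning: the readings of product and starting material sum to 98.5% at 10.0 h. We commit to the straight line, with the run-down as its low edge.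

The forecast gives 0.7%, 7.5% and 18%, on the ground that “The rate then falls to 1.35%/h and 1.0%/h”. Here we differ, and our figure for 20 h stands higher. The gain between the last two readings falls 1.2 points short of the line, which is less than the 1.4 points scatter of a difference of two readings.

The flask gives 1.23%, 6.40% and 25.3%.

    partner → decomposed reagent (k = 0.0160 h⁻¹)
    catalyst intermediate C ⇌ catalyst intermediate D (K = 0.140, k = 7.90 h⁻¹)
    catalyst intermediate D ⇌ free catalyst + product (K = 140 M, k = 39.0 h⁻¹)
    starting material + free catalyst → catalyst intermediate A (k = 400 M⁻¹ h⁻¹)
    catalyst intermediate B → by-product + catalyst intermediate C (k = 41.0 h⁻¹)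
    partner + catalyst intermediate A ⇌ catalyst intermediate B (K = 0.550 M⁻¹, k = 1100 M⁻¹ h⁻¹)

Catalyst intermediate C, the resting state over these hours, holds 80.2% of the catalyst charged at 2.00 h and 76.4% at 20.0 h. Carried further, n reaches the whole charge of starting material at 80.6 h, but at 200 h this flask holds 71.1% product, with partner at 0%.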